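## Retrosynthetic overview

1. The only ring of the target, the tetrahydrofuran, is closed last. The O1–C2 bond forms by intramolecular oxa-Michael (1,6-conjugate) addition of a primary alcohol to a para-quinone methide released from a benzylic sulfone; the silyl groups come off in the same pot.
2. The acyclic diol precursor comes from hydride reduction of a trans-α,β-disubstituted γ-(menthyloxy)butyrolactone, a temporary ring.
3. That lactone is made in one three-component operation: Michael addition of a lithiated benzylic sulfone (catechol ring + C2) to (5R)-5-menthyloxy-2(5H)-furanone, anti-aldol of the resulting enolate with O-silyl vanillin, and in situ O-silylation.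
4. Three branches feed this coupling: the sulfone (3 steps from protocatechualdehyde), the butenolide (2 steps from furfural and l-menthol) and the aldehyde (1 step from vanillin).

Labels used below: THF atoms O1, C2 (bears the catechol ring), C3 (bears CH2OH), C4, C5; the carbinol carbon on C4 is C7. The target is (2S,3R,4R) in the ring and R at C7 (2,3-trans, 3,4-cis).

Assumption: the sulfonyl-bearing benzylic carbon in 12 and 13 is carried as a mixture of epimers, since it becomes sp2 in the quinone methide.

## Route

**Step 1**
Reactants: 1, 3,4-dihydroxybenzaldehyde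
Product: 2, 3,4-bis(triisopropylsilyloxy)benzaldehyde
Conditions: TIPSCl (2.4 equiv), imidazole, DMF, 40 °C
Reagents that add atoms: TIPSCl, CC(C)[Si](Cl)(C(C)C)C(C)C
Why: Standard phenol O-silylation; TIPS is chosen because it survives organolithium and LiAlH4 and is removed rapidly by fluoride.

**Step 2**
Reactants: 2
Product: 3, [3,4-bis(triisopropylsilyloxy)phenyl]methanol
Conditions: NaBH4, THF/MeOH, 0 °C
Reagents that add atoms: none
Why: Chemoselective hydride reduction of the aldehyde; aryl TIPS ethers are stable to borohydride.

**Step 3**
Reactants: 3; 4, sodium p-toluenesulfinate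
Product: 5, 4-[(p-tolylsulfonyl)methyl]-1,2-bis(triisopropylsilyloxy)benzene
Conditions: PPh3, NBS, CH2Cl2, 0 °C; then 4, Bu4NI (cat.), DMF, rt (one pot)
Reagents that add atoms: none (the sulfonyl group comes from 4)
Why: Appel bromination followed by SN2 S-alkylation of the sulfinate by the activated benzylic bromide gives the sulfone.

**Step 4**
Reactants: 6, furfural
Product: 7, 5-hydroxy-2(5H)-furanone (racemic)
Conditions: O2, hν, rose bengal (cat.), MeOH, rt
Reagents that add atoms: singlet oxygen, O=O
Why: Photooxygenation: [4+2] addition of singlet oxygen to the furan and fragmentation of the endoperoxide in methanol, with loss of the formyl carbon as methyl formate, gives the γ-hydroxybutenolide.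

**Step 5**
Reactants: 7; 8, (−)-menthol (1R,2S,5R)
Product: 9, (5R)-5-[(1R,2S,5R)-menthyloxy]-2(5H)-furanone
Conditions: CSA (cat.), toluene, reflux, Dean–Stark; crystallise from petroleum ether, re-equilibrate and recycle the mother liquor
Reagents that add atoms: none (menthyl group comes from 8)
Why: Acid-catalysed acetalisation of the pseudo-acid; the two C5 epimers interconvert under acid and the (5R) diastereomer crystallises (crystallisation-induced asymmetric transformation).

**Step 6**
Reactants: 10, vanillin
Product: 11, 3-methoxy-4-(triisopropylsilyloxy)benzaldehyde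
Conditions: TIPSCl, imidazole, DMF, rt
Reagents that add atoms: TIPSCl, CC(C)[Si](Cl)(C(C)C)C(C)C
Why: Phenol O-silylation; masks the acidic OH for the enolate step.

**Step 7** (three-component coupling)
Reactants: 5; 9; 11
Product: 12, (3S,4R,5R)-4-{[3,4-bis(TIPSO)phenyl](p-tolylsulfonyl)methyl}-3-{(R)-(tert-butyldimethylsilyloxy)[3-methoxy-4-(TIPSO)phenyl]methyl}-5-[(1R,2S,5R)-menthyloxy]dihydrofuran-2(3H)-one (ring H3/H4 trans, H4/H5 trans; sulfonyl carbon as epimer mixture)
Conditions: 5, n-BuLi, THF, −78 °C; then 9, −78 °C; then 11, −78 °C; then TBSOTf, −78 → −30 °C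
Reagents that add atoms: TBSOTf, CC(C)(C)[Si](C)(C)OS(=O)(=O)C(F)(F)F
Why: Tandem Michael addition–aldol: the α-sulfonyl benzyl anion adds 1,4 to the butenolide anti to the menthyloxy group (sets C3), the resulting E-configured lactone enolate adds to the aldehyde anti to the new substituent through a Zimmerman–Traxler chair to give the trans-lactone anti-aldol (sets C4 and C7; about 4:1 at C7 expected, minor epimer removed by chromatography here or at the end), and the aldolate is silylated in situ.

**Step 8**
Reactants: 12
Product: 13, (2R,3R)-2-{(R)-(tert-butyldimethylsilyloxy)[3-methoxy-4-(TIPSO)phenyl]methyl}-3-{[3,4-bis(TIPSO)phenyl](p-tolylsulfonyl)methyl}butane-1,4-diol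
Conditions: LiAlH4, THF, 0 °C; Rochelle salt work-up
Reagents that add atoms: none
Why: Hydride reduction of the lactone; the opened lactol expels menthoxide from the γ-acetal, so both carbonyl-level carbons end as CH2OH. Reduction of the transient aldehydes is much faster than α-epimerisation, so C3, C4 and C7 are unchanged, and the aryl TIPS ethers, TBS ether and sulfone are inert at 0 °C.

**Step 9** (key ring closure and global deprotection)
Reactants: 13
Product: 14, (2S,3R,4R)-2-(3,4-dihydroxyphenyl)-4-[(R)-hydroxy(4-hydroxy-3-methoxyphenyl)methyl]-3-(hydroxymethyl)tetrahydrofuran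
Conditions: TBAF (excess), degassed THF, −20 → 0 °C, 1 h; then rt, 12 h; AcOH quench
Reagents that add atoms: none
Why: Fluoride cleaves the aryl silyl ethers first, and the para-phenoxide expels p-toluenesulfinate (1,6-elimination) to give the p-quinone methide. The C5 hydroxyl captures it 5-exo-trig in an intramolecular oxa-Michael (1,6-conjugate) addition, placing the aryl group trans to the C3 hydroxymethyl (sets C2 as S). The C7 oxygen is still silylated at this point and cannot compete; slower cleavage of the secondary TBS ether at rt then gives the target.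

## Compound list

1 | 3,4-dihydroxybenzaldehyde | O=Cc1ccc(O)c(O)c1 | starting material
2 | 3,4-bis(triisopropylsilyloxy)benzaldehyde | O=Cc1ccc(O[Si](C(C)C)(C(C)C)C(C)C)c(O[Si](C(C)C)(C(C)C)C(C)C)c1 | intermediate
3 | [3,4-bis(triisopropylsilyloxy)phenyl]methanol | OCc1ccc(O[Si](C(C)C)(C(C)C)C(C)C)c(O[Si](C(C)C)(C(C)C)C(C)C)c1 | intermediate
4 | sodium p-toluenesulfinate | Cc1ccc(cc1)S(=O)[O-].[Na+] | starting material
5 | 4-[(p-tolylsulfonyl)methyl]-1,2-bis(triisopropylsilyloxy)benzene | Cc1ccc(cc1)S(=O)(=O)Cc1ccc(O[Si](C(C)C)(C(C)C)C(C)C)c(O[Si](C(C)C)(C(C)C)C(C)C)c1 | intermediate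
6 | furfural | O=Cc1ccco1 | starting material
7 | 5-hydroxy-2(5H)-furanone | OC1OC(=O)C=C1 | intermediate
8 | (−)-menthol | CC(C)[C@@H]1CC[C@@H](C)C[C@H]1O | starting material
9 | (5R)-5-[(1R,2S,5R)-menthyloxy]-2(5H)-furanone | O=C1C=C[C@H](O[C@@H]2C[C@H](C)CC[C@H]2C(C)C)O1 | intermediate
10 | vanillin | COc1cc(C=O)ccc1O | starting material
11 | 3-methoxy-4-(triisopropylsilyloxy)benzaldehyde | COc1cc(C=O)ccc1O[Si](C(C)C)(C(C)C)C(C)C | intermediate
12 | tandem Michael–aldol lactone (see Step 7) | O=C1O[C@@H](O[C@@H]2C[C@H](C)CC[C@H]2C(C)C)[C@H](C(c2ccc(O[Si](C(C)C)(C(C)C)C(C)C)c(O[Si](C(C)C)(C(C)C)C(C)C)c2)S(=O)(=O)c2ccc(C)cc2)[C@H]1[C@@H](O[Si](C)(C)C(C)(C)C)c1ccc(O[Si](C(C)C)(C(C)C)C(C)C)c(OC)c1 | intermediate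
13 | sulfonyl diol (see Step 8) | OC[C@H](C(c1ccc(O[Si](C(C)C)(C(C)C)C(C)C)c(O[Si](C(C)C)(C(C)C)C(C)C)c1)S(=O)(=O)c1ccc(C)cc1)[C@H](CO)[C@@H](O[Si](C)(C)C(C)(C)C)c1ccc(O[Si](C(C)C)(C(C)C)C(C)C)c(OC)c1 | intermediate
14 | (2S,3R,4R)-2-(3,4-dihydroxyphenyl)-4-[(R)-hydroxy(4-hydroxy-3-methoxyphenyl)methyl]-3-(hydroxymethyl)tetrahydrofuran | COc1cc([C@H](O)[C@H]2CO[C@H](c3ccc(O)c(O)c3)[C@H]2CO)ccc1O | target

## Step count

Total steps: 9 (branches of 3, 2 and 1 steps; coupling; 2 finishing steps).
Longest linear sequence: 6 (steps 1, 2, 3, 7, 8, 9), which is two thirds of the total.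

## Steps most likely to fail

1. **Step 7.** The adduct keeps an acidic α-sulfonyl C–H that can quench the lactone enolate or the aldolate by proton transfer, and the anti/syn ratio at C7 may be modest.
 Fallback: use the 2-aryl-1,3-dithiane of aldehyde 2 as the Michael donor (no residual acidic H). Unmask it to the aryl ketone so that hydride reduction gives a C2 benzylic alcohol as the quinone methide precursor. If C7 selectivity is still poor, oxidise the aldol to the C7 ketone and set C7 by reagent-controlled reduction with (S)-Me-CBS instead of by the aldol.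

2. **Step 9.** The catechol quinone methide may tautomerise to a vinylphenol or o-quinone, the free catecholate may oxidise, or the C7 TBS ether may be lost early so that the C7 oxygen competes and gives the 2,5-diaryl THF.
 Fallback: close the ring while all phenols are still silylated, by mild acid-catalysed SN1 cycloetherification of a C2 benzylic alcohol analogue (from the dithiane route) with CSA in CH2Cl2 at 0 °C, then deprotect with TBAF/AcOH.

3. **Step 8.** If an aryl silyl ether is lost, the quinone methide would be released in the presence of hydride and reduced to the benzyl compound; LiAlH4 may also deprotonate the sulfone.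
 Fallback: change the trigger so hydride cannot unmask it. Protect the para-oxygen of the catechol ring as an allyl ether (regioselective 4-O-allylation of 1, then 3-O-TIPS) and release the phenol after reduction with Pd(0)/morpholine, followed by base to form the quinone methide. This adds one step to the sulfone branch.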